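# Proposed total synthesis of CNP0219601.2 from (R)-carvone by a ring-B-closing vinylogous Michael addition

## The problem

The target 27 is a cis-fused octalin, numbered here C1 (trienoic acid), C2 (exocyclic enone carbon), C3 (methyl), C4, C4a, C5, C6 (methyl), C7 (hydroxyl), C8 (methyl), C8a; ring A is the cyclohexene and ring B the cyclohexane. Six stereocenters have to be set: C8a and C4a (cis fusion), C1 (side chain anti to C8 across ring A) and the C6/C7/C8 methyl–hydroxyl–methyl triad, which is all-equatorial in the ring B chair that keeps C1 equatorial and C4 axial. C8a can control C1 (alkylation anti to its substituent) and C4a (a tether on C8a can only reach C4a from its own face when the new bond forms axially on ring A). C6 and C8 flank C7 and can be left to equilibration while C7 is a ketone, after which C7 is set by hydride delivery. The fragile parts are the cross-conjugated dienone with its hydroxymethyl ketone, the (2E,4Z,6E)-trienoic acid with its Z-trisubstituted alkene, and above all C1–H, which lies between both π systems and becomes base-labile once either is present. A formyl group on C1 next to a C2 carbonyl would be a β-dicarbonyl compound and would erase C1, so the C1 chain has to be grown while C2 is sp3, and the dienone and the acid have to appear late and without strong base. The structural feature that invites the key step is that ring A (C3 methyl, C3=C4 alkene, C2 oxygen, C8a stereocenter) plus C8, its methyl and C7 map onto (R)-carvone 1 with no atom missing or left over. The γ-carbon of the carvone enone is C4a, and an isopropenyl ketone grown on the carvone isopropenyl group puts its terminal carbon C5 within reach, so a vinylogous Michael addition closes ring B.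

## Retrosynthesis

**27 ⇐ 26 ⇐ 24 + 25.** The side chain is numbered C1′ (carboxyl) to C7′ (on ring carbon C1). The last carbon–carbon bond cut is C3′–C4′: a Heck reaction of the (Z)-alkenyl iodide 24 with acrylic acid 25 would give the free acid 26 directly. The neighbouring cut at C2′=C3′ (phosphonate olefination) would leave an ester to be saponified on a dienone whose C1–H is base-labile. The forward reaction has to retain the Z geometry of the iodide and deliver an E acrylate; removal of two silyl ethers from 26 then ends the route.

**24 ⇐ 23.** The exocyclic C2=C bond and the adjacent ketone are traced to the tertiary propargylic alcohol 23 by a Meyer–Schuster transposition. Direct olefination of a C2 ketone flanked by the C3 methyl and a branched C1 is the alternative, but a ketophosphonate is unlikely to add there, whereas a linear acetylide should. The rearrangement also delivers the hydroxymethyl ketone at the correct oxidation level. The forward step must move oxygen across the alkyne and not across the C3=C4 alkene; the alkene geometry should follow from thermodynamics (acyl group away from the C3 methyl).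

**23 ⇐ 20 + 21; 20 ⇐ 18 + 19.** C4′=C5′ and C6′=C7′ are cut as two Wittig bonds. The α-iodoethylidene ylide from 21 turns enal 20 into the (Z)-iodide (22, then 23 after loss of the tertiary silyl group), and the formyl-stabilised ylide 19 turns aldehyde 18 into 20. A cross-coupling cut at C5′–C6′ would need a C1 alkyne and a regioselective hydrometalation; the chosen cuts use the C1 formyl group directly and give each trisubstituted alkene with the geometry inherent to its ylide type. A formyl group on C1 is tolerable only because C2 is a protected sp3 carbinol at this stage.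

**18 ⇐ 17 ⇐ 14 + 15.** The C2–alkyne bond is cut to ring A enone 14 and propargyl silyl ether 15. The adduct (dialkoxide 16) is capped in the flask as the bis(trimethylsilyl) ether 17, whose primary silyl ether is oxidised directly to aldehyde 18. Capping the tertiary oxygen matters: a free C2 alkoxide next to a C1 chain conjugated to a carbonyl could open ring A by a vinylogous retro-aldol cleavage. The forward addition must be 1,2 and must not enolise the ketone.

**14 ⇐ 13 ⇐ 12 ⇐ 11.** These are functional-group changes. The benzyl ether is removed before the alkyne arrives, because no debenzylation is compatible with an alkyne and a tertiary allylic–propargylic carbinol. The C7 hydroxyl is silylated (13) and comes from chemoselective reduction of the saturated ketone of diketone 11 (12). The reduction has to distinguish the C7 ketone from the ring A enone and deliver the equatorial carbinol.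

**11 ⇐ 9 (through dienolate 10).** Cutting C4a–C5 opens ring B to the carvone derivative 9. Cuts at C8–C8a or C5–C6 would discard the carvone correspondence and require ring B to be assembled from acyclic pieces; the C4a–C5 cut removes one ring and two stereocenters (C4a, C6) and leaves a monocycle whose only fixed centers are C8a and C1. The forward reaction must be γ-selective, cis-selective, and allow C6 and C8 to equilibrate.

**9 ⇐ 8 ⇐ 6 + 7; 6 ⇐ 5 ⇐ 4.** The C6–C7 bond is cut to aldehyde 6 and isopropenylmagnesium bromide 7, followed by oxidation of carbinol 8. Aldehyde 6 is the hydride-shift isomer of epoxide 5, which is the peracid product of 4. The forward steps must discriminate the isopropenyl alkene from the enone alkene and the aldehyde from the enone carbonyl; the C8 configuration is left open because it converges later.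

**4 ⇐ 1 + 2 (through 3).** The C1–CH2 bond is cut to (R)-carvone 1 and benzyl chloromethyl ether 2 via the kinetic enolate 3. This puts the C1 carbon in place before any other stereocenter exists and uses C8a to direct it anti.

## Roads not taken

**Alternative 1:** The cut is at C4a–C8a and C3=C4, so that both rings come from the open-chain enone aldehyde A2. In the forward step a secondary amine would form the enamine of the C4 aldehyde, C4a would add to the enone carbon C8a (ring B), and the ethyl ketone thus freed would condense through C3 onto the C4 aldehyde (ring A), giving octalinone A1. Its merits are real: two rings and the C4a/C8a pair arise in one catalytic operation, and the C6–C8 triad, including the C7 carbinol, is set by acyclic reagent control. In that respect it is better than the chosen plan, which relies on equilibration for C6/C8 and on a ketone reduction of uncertain facial bias for C7. Its weak points are the length of the acyclic synthesis of A2, the need for the catalyst to override or match the existing triad in the Michael step, and a C1 that is still unsubstituted in A1, so that the side-chain carbon must be introduced late, next to the ring fusion, on a precious intermediate. The chosen plan sets against this that C8a and all of ring A are bought with carvone, that the C1 carbon is installed in the first step, and that the bicyclic core is reached in six steps.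

**Alternative 2:** The cut is at C4–C4a. Zerovalent palladium would insert into the (Z)-iodoalkene of A4, the alkenylpalladium would add to C4a of the ring B cyclohexene in a 6-exo mode, and β-hydride elimination toward C6 would release hexalin A3. The cis fusion follows from geometry under neutral conditions, with no epimerisable intermediate, and the C2 oxygen and the C1 carbon are present at useful oxidation levels; on the security of C4a this road is at least as good as the chosen one. Its weak points are that A4 already carries the C7/C8 centers on the ring and C1/C2 on the chain and needs a long stereocontrolled assembly, and that A3 contains a C5=C6 alkene that has to be hydrogenated face-selectively to set C6 in the presence of the equally substituted C3=C4 alkene. The chosen plan sets C6 thermodynamically instead and needs no alkene differentiation, at the price of a base-mediated ring closure.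

**Alternative 3:** The cuts are at C8–C8a and C5–C6, a [3+3] annulation of 3-pentanone A6 with the racemic Morita–Baylis–Hillman carbonate A7. A chiral amine would form the enamine of A6, which would substitute the carbonate with allylic transposition so that the new bond ends at C8a. The second α-carbon would then add to the regenerated acrylate terminus C5, giving cyclohexanone A5. This is probably the shortest entry to ring B with the methyl–carbonyl–methyl array, uses achiral commodity materials, and treats C6 and C8 as thermodynamic centers exactly as the chosen plan does. Its weak points are that four stereocenters and the absolute configuration rest on a cascade that must also resolve a racemic electrophile, that ring A still has to be annulated (ester to aldehyde, ketal removal, aldol condensation), and that C1 is again unsubstituted afterwards. The C7 ketone reduction problem is shared with the chosen plan. Against the shorter ring B synthesis, the chosen plan offers an absolute configuration taken from the chiral pool, a finished ring A, and the C1 carbon in place from the start.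

Key step: step 6

Remark on the chemistry: compounds 5, 6, 8, 9 and 10 are carried as mixtures of C8 epimers (8 also at C7), and 16–23 as either C2 epimer. These centers are equilibrated or destroyed later, so their SMILES leave them open.

## Route

Step 1
Reactants: 1 (R)-(−)-carvone; 2 benzyl chloromethyl ether
Product: 4 (5R,6R)-6-[(benzyloxy)methyl]-2-methyl-5-(prop-1-en-2-yl)cyclohex-2-en-1-one (benzyloxymethyl trans to isopropenyl), via lithium dienolate 3 (not isolated)
Conditions: LiN(i-Pr)2, THF, −78 °C; then 2, −78 → −40 °C
Reagents that add atoms: none
Why: Kinetic deprotonation gives the cross-conjugated α′-enolate, which is C-alkylated by the reactive chloromethyl ether (enolate alkylation). The electrophile should enter anti to the adjacent isopropenyl group, and the trans product is also the thermodynamic one.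

Step 2
Reactants: 4
Product: 5 (5R,6R)-6-[(benzyloxy)methyl]-2-methyl-5-(2-methyloxiran-2-yl)cyclohex-2-en-1-one (both oxirane epimers)
Conditions: mCPBA, CH2Cl2, 0 °C
Reagents that add atoms: meta-chloroperoxybenzoic acid, OOC(=O)c1cccc(Cl)c1
Why: Prilezhaev epoxidation is selective for the electron-rich 1,1-disubstituted alkene over the electron-poor enone alkene. No facial control is expected or needed at C8.

Step 3
Reactants: 5
Product: 6 2-{6-[(benzyloxy)methyl]-4-methyl-5-oxocyclohex-3-en-1-yl}propanal (ring centers as in 4; both C8 epimers)
Conditions: BF3·OEt2 (0.3 equiv), CH2Cl2, −78 → −30 °C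
Reagents that add atoms: none
Why: Meinwald rearrangement: the Lewis acid opens the 2,2-disubstituted oxirane at the tertiary carbon and a 1,2-hydride shift from the CH2 terminus gives the α-branched aldehyde. The new C8 center forms unselectively and converges in step 6.

Step 4
Reactants: 6; 7 isopropenylmagnesium bromide
Product: 8 6-[(benzyloxy)methyl]-5-(3-hydroxy-4-methylpent-4-en-2-yl)-2-methylcyclohex-2-en-1-one (ring centers as in 4; C7/C8 diastereomer mixture)
Conditions: 7, THF, −78 °C; aq. NH4Cl
Reagents that add atoms: none
Why: Grignard addition is chemoselective for the aldehyde over the conjugated, doubly α-substituted ring ketone at low temperature. The carbinol configuration is irrelevant because it is oxidised next.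

Step 5
Reactants: 8
Product: 9 6-[(benzyloxy)methyl]-2-methyl-5-(4-methyl-3-oxopent-4-en-2-yl)cyclohex-2-en-1-one (ring centers as in 4; C8 epimer mixture)
Conditions: Dess–Martin periodinane, CH2Cl2, 0 °C
Reagents that add atoms: none
Why: Dess–Martin oxidation of the allylic secondary carbinol gives the isopropenyl ketone under neutral conditions. The ring enone and benzyl ether are inert; the product is a reactive Michael acceptor and is used directly.

Step 6
Reactants: 9
Product: 11 cis-fused 1-[(benzyloxy)methyl]-3,6,8-trimethyl-4a,5,6,8a-tetrahydronaphthalene-2,7(1H,8H)-dione (H-4a syn to H-8a; benzyloxymethyl anti to C8; C6 and C8 methyls equatorial; stereocenters as in 27), via potassium dienolate 10 (not isolated)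
Conditions: t-BuOK (0.3 equiv), t-BuOH–THF (1:4), 0.01 M, −20 → 23 °C
Reagents that add atoms: none
Why: t-Butoxide reversibly removes a γ-proton from C4a of the ring A enone to give the through-conjugated potassium dienolate 10 (O–C2=C3–C4=C4a), whose γ-terminus C4a adds to the terminal carbon C5 of the pendant isopropenyl ketone; protonation of the resulting C6 enolate by t-BuOH returns the base and the ring A enone. The closest known reaction type is the intramolecular vinylogous (γ-selective) Michael addition of cyclohexenone dienolates, in effect the Michael half of a Robinson annulation run through the γ-carbon. Ring B closes in a 6-(enolexo)-endo-trig mode. C4a is controlled by C8a: the new bond must form axially on ring A for overlap with the dienolate, and an axial bond can be bridged to the adjacent tether only when that tether is pseudo-equatorial, which enforces the cis fusion. C6 is created by protonation and, like C8, is epimerisable next to the C7 ketone; both methyls are expected to settle equatorial in the ring B chair that keeps C1 equatorial and C4 axial, because the other all-equatorial diastereomer would push the C8 methyl into a syn-pentane contact with the C1 benzyloxymethyl group, so both C8 epimers of 9 should converge. The step needs γ-selectivity: α-attack through C3 would require a bridged eight-membered ring, and α′-attack through C1 would build a quaternary center between two tertiary ones and is reversible by retro-Michael cleavage, so the six-membered γ-adduct should accumulate. High dilution suppresses intermolecular Michael addition, and substoichiometric base at low temperature limits β-elimination of benzyl alkoxide from the C1 enolate.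

Step 7
Reactants: 11
Product: 12 1-[(benzyloxy)methyl]-7-hydroxy-3,6,8-trimethyl-4a,5,6,7,8,8a-hexahydronaphthalen-2(1H)-one (C7 hydroxyl equatorial and trans to both methyls; stereocenters as in 27)
Conditions: NaBH4, EtOH–CH2Cl2 (1:1), −78 → −40 °C
Reagents that add atoms: none
Why: Borohydride reduces a saturated ketone faster than a conjugated, doubly α-substituted enone at low temperature (chemoselective carbonyl reduction). Axial hydride delivery past H-5 and H-8a would give the equatorial carbinol, although the preference at a ketone flanked by two equatorial methyls is expected to be modest. A 7-epimer would be separated and returned to 11 by oxidation.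

Step 8
Reactants: 12
Product: 13 1-[(benzyloxy)methyl]-7-[(tert-butyldimethylsilyl)oxy]-3,6,8-trimethyl-4a,5,6,7,8,8a-hexahydronaphthalen-2(1H)-one (stereocenters as in 27)
Conditions: t-BuMe2SiOTf, 2,6-lutidine, CH2Cl2, −78 → 0 °C
Reagents that add atoms: tert-butyldimethylsilyl trifluoromethanesulfonate, CC(C)(C)[Si](C)(C)OS(=O)(=O)C(F)(F)F
Why: Silyl triflate silylation protects the hindered secondary hydroxyl. With the weak base 2,6-lutidine the enone is not converted into a dienol ether.

Step 9
Reactants: 13
Product: 14 7-[(tert-butyldimethylsilyl)oxy]-1-(hydroxymethyl)-3,6,8-trimethyl-4a,5,6,7,8,8a-hexahydronaphthalen-2(1H)-one (stereocenters as in 27)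
Conditions: BCl3, C6HMe5, CH2Cl2, −78 °C; MeOH
Reagents that add atoms: none
Why: Lewis-acid debenzylation with pentamethylbenzene as a non-basic benzyl cation scavenger cleaves the primary benzyl ether at −78 °C and spares the hindered silyl ether and the enone. It is done here because later intermediates carry an alkyne and an ionisable tertiary carbinol.

Step 10
Reactants: 14; 15 tert-butyldimethyl(prop-2-yn-1-yloxy)silane
Product: 17 2-{3-[(tert-butyldimethylsilyl)oxy]prop-1-yn-1-yl}-7-[(tert-butyldimethylsilyl)oxy]-3,6,8-trimethyl-2-[(trimethylsilyl)oxy]-1-{[(trimethylsilyl)oxy]methyl}-1,2,4a,5,6,7,8,8a-octahydronaphthalene (C2 epimer not assigned; other stereocenters as in 27), via dilithium dialkoxide 16 (not isolated)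
Conditions: 15, n-BuLi, THF, −78 °C; CeCl3, −78 °C; 14, −78 → −40 °C; then Me3SiCl, Et3N, −40 → 23 °C
Reagents that add atoms: chlorotrimethylsilane, C[Si](C)(C)Cl
Why: The organocerium acetylide adds 1,2 to the hindered, enolisable enone (carbonyl alkynylation) after the first equivalent has deprotonated the hydroxyl. Both alkoxides are silylated in the flask so that no free C2 alkoxide exists later beside a carbonyl-conjugated C1 chain; the C2 configuration is irrelevant.

Step 11
Reactants: 17
Product: 18 2-{3-[(tert-butyldimethylsilyl)oxy]prop-1-yn-1-yl}-7-[(tert-butyldimethylsilyl)oxy]-3,6,8-trimethyl-2-[(trimethylsilyl)oxy]-1,2,4a,5,6,7,8,8a-octahydronaphthalene-1-carbaldehyde (stereocenters as in 17)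
Conditions: (COCl)2, DMSO, CH2Cl2, −78 → −40 °C; Et3N, −78 → 0 °C
Reagents that add atoms: none
Why: Under Swern conditions a primary trimethylsilyl ether is cleaved by the chlorosulfonium salt and oxidised directly to the aldehyde, whereas the tertiary trimethylsilyl ether and the TBS ethers are inert. Because C2 is sp3, the C1 aldehyde is an ordinary α-branched aldehyde; it is kept cold and used at once.

Step 12
Reactants: 18; 19 2-(triphenylphosphoranylidene)propanal
Product: 20 (E)-3-[2-{3-[(tert-butyldimethylsilyl)oxy]prop-1-yn-1-yl}-7-[(tert-butyldimethylsilyl)oxy]-3,6,8-trimethyl-2-[(trimethylsilyl)oxy]-1,2,4a,5,6,7,8,8a-octahydronaphthalen-1-yl]-2-methylprop-2-enal (stereocenters as in 17)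
Conditions: 19, toluene, 90 °C
Reagents that add atoms: none
Why: Wittig olefination with a stabilised, non-basic formyl ylide gives the (E)-2-methyl enal (C6′=C7′) under thermodynamic control of the betaine collapse. The product enal is less electrophilic than 18, so the reaction stops after one homologation.

Step 13
Reactants: 20; 21 ethyltriphenylphosphonium iodide
Product: 23 2-{3-[(tert-butyldimethylsilyl)oxy]prop-1-yn-1-yl}-7-[(tert-butyldimethylsilyl)oxy]-1-[(1E,3Z)-4-iodo-2-methylpenta-1,3-dien-1-yl]-3,6,8-trimethyl-1,2,4a,5,6,7,8,8a-octahydronaphthalen-2-ol (stereocenters as in 17), via silyl-protected iododiene 22 (not isolated)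
Conditions: 21, n-BuLi, THF, 23 °C; I2, −78 °C; NaN(SiMe3)2, −20 °C; 20, −78 °C; then K2CO3, MeOH, 23 °C
Reagents that add atoms: iodine, II
Why: Stork–Zhao-type Wittig olefination with the α-iodoethylidene ylide gives the (Z)-2-iodoalkene under kinetic control (iodine cis to the chain), which fixes the later 4′Z geometry. The aldehyde reacts much faster than its γ-position is deprotonated at −78 °C, and methanolysis then removes only the tertiary trimethylsilyl ether.

Step 14
Reactants: 23
Product: 24 (3E)-1-[(tert-butyldimethylsilyl)oxy]-3-{7-[(tert-butyldimethylsilyl)oxy]-1-[(1E,3Z)-4-iodo-2-methylpenta-1,3-dien-1-yl]-3,6,8-trimethyl-4a,5,6,7,8,8a-hexahydronaphthalen-2(1H)-ylidene}propan-2-one (acyl group syn to C1; stereocenters as in 27)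
Conditions: MoO2(acac)2 (5 mol %), AuCl(PPh3) (5 mol %), AgOTf (5 mol %), toluene, 23 °C
Reagents that add atoms: none
Why: Meyer–Schuster rearrangement: the tertiary alcohol forms a molybdate ester whose oxo group is delivered to the distal carbon of the gold-activated alkyne, and the resulting allenol tautomerises to the enone. The alkyne-specific activation should disfavour transposition across C3=C4, and the E isomer is expected because the alternative forces the acyl group against the in-plane C3 methyl (allylic 1,3-strain).

Step 15
Reactants: 24; 25 acrylic acid
Product: 26 (2E,4Z,6E)-7-{7-[(tert-butyldimethylsilyl)oxy]-2-[(E)-3-[(tert-butyldimethylsilyl)oxy]-2-oxopropylidene]-3,6,8-trimethyl-1,2,4a,5,6,7,8,8a-octahydronaphthalen-1-yl}-4,6-dimethylhepta-2,4,6-trienoic acid (stereocenters as in 27)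
Conditions: 25, Pd(OAc)2 (10 mol %), n-Bu4NCl, NaHCO3, DMF, 23 → 40 °C, dark
Reagents that add atoms: none
Why: Heck reaction under ligand-free phase-transfer conditions: oxidative addition retains the Z geometry of the iodide, and syn insertion of acrylate followed by syn β-hydride elimination gives the E acrylic acid. The only base is hydrogen carbonate, which should not deprotonate C1–H of the dienone.

Step 16
Reactants: 26
Product: 27 (2E,4Z,6E)-7-[(1R,2E,4aS,6S,7R,8R,8aR)-7-hydroxy-2-(3-hydroxy-2-oxopropylidene)-3,6,8-trimethyl-1,2,4a,5,6,7,8,8a-octahydronaphthalen-1-yl]-4,6-dimethylhepta-2,4,6-trienoic acid (CNP0219601.2)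
Conditions: HF·pyridine, pyridine, THF, 0 → 23 °C
Reagents that add atoms: none
Why: Buffered fluoride desilylation removes the primary and the hindered secondary silyl ether under weakly acidic conditions. The dienone, the Z-alkene and C1 should all tolerate these conditions.

## Compound list

1 | (R)-(−)-carvone | CC1=CC[C@H](CC1=O)C(C)=C | starting material
2 | benzyl chloromethyl ether | ClCOCc1ccccc1 | starting material
3 | lithium (R)-6-methyl-3-(prop-1-en-2-yl)cyclohexa-1,5-dien-1-olate (kinetic enolate of 1) | [Li+].CC1=CC[C@@H](C(C)=C)C=C1[O-] | intermediate
4 | (5R,6R)-6-[(benzyloxy)methyl]-2-methyl-5-(prop-1-en-2-yl)cyclohex-2-en-1-one | CC1=CC[C@@H](C(C)=C)[C@H](COCc2ccccc2)C1=O | intermediate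
5 | 6-[(benzyloxy)methyl]-2-methyl-5-(2-methyloxiran-2-yl)cyclohex-2-en-1-one (ring centers as in 4; oxirane epimers) | CC1=CC[C@@H](C2(C)CO2)[C@H](COCc3ccccc3)C1=O | intermediate
6 | 2-{6-[(benzyloxy)methyl]-4-methyl-5-oxocyclohex-3-en-1-yl}propanal (ring centers as in 4; C8 epimers) | CC1=CC[C@@H](C(C)C=O)[C@H](COCc2ccccc2)C1=O | intermediate
7 | isopropenylmagnesium bromide | CC(=C)[Mg]Br | starting material
8 | 6-[(benzyloxy)methyl]-5-(3-hydroxy-4-methylpent-4-en-2-yl)-2-methylcyclohex-2-en-1-one (ring centers as in 4; C7/C8 mixture) | CC1=CC[C@@H](C(C)C(O)C(C)=C)[C@H](COCc2ccccc2)C1=O | intermediate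
9 | 6-[(benzyloxy)methyl]-2-methyl-5-(4-methyl-3-oxopent-4-en-2-yl)cyclohex-2-en-1-one (ring centers as in 4; C8 epimers) | CC1=CC[C@@H](C(C)C(=O)C(C)=C)[C@H](COCc2ccccc2)C1=O | intermediate
10 | potassium through-conjugated dienolate of 9 (O–C2=C3–C4=C4a) | [K+].CC1=C([O-])[C@@H](COCc2ccccc2)[C@H](C(C)C(=O)C(C)=C)C=C1 | intermediate
11 | cis-fused 1-[(benzyloxy)methyl]-3,6,8-trimethyl-4a,5,6,8a-tetrahydronaphthalene-2,7(1H,8H)-dione | CC1=C[C@H]2C[C@H](C)C(=O)[C@H](C)[C@H]2[C@H](COCc3ccccc3)C1=O | intermediate
12 | 1-[(benzyloxy)methyl]-7-hydroxy-3,6,8-trimethyl-4a,5,6,7,8,8a-hexahydronaphthalen-2(1H)-one | CC1=C[C@H]2C[C@H](C)[C@@H](O)[C@H](C)[C@H]2[C@H](COCc3ccccc3)C1=O | intermediate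
13 | 1-[(benzyloxy)methyl]-7-[(tert-butyldimethylsilyl)oxy]-3,6,8-trimethyl-4a,5,6,7,8,8a-hexahydronaphthalen-2(1H)-one | CC1=C[C@H]2C[C@H](C)[C@@H](O[Si](C)(C)C(C)(C)C)[C@H](C)[C@H]2[C@H](COCc3ccccc3)C1=O | intermediate
14 | 7-[(tert-butyldimethylsilyl)oxy]-1-(hydroxymethyl)-3,6,8-trimethyl-4a,5,6,7,8,8a-hexahydronaphthalen-2(1H)-one | CC1=C[C@H]2C[C@H](C)[C@@H](O[Si](C)(C)C(C)(C)C)[C@H](C)[C@H]2[C@H](CO)C1=O | intermediate
15 | tert-butyldimethyl(prop-2-yn-1-yloxy)silane | C#CCO[Si](C)(C)C(C)(C)C | starting material
16 | dilithium dialkoxide of the C2 alkynyl carbinol (C2 epimer not assigned) | [Li+].[Li+].CC1=C[C@H]2C[C@H](C)[C@@H](O[Si](C)(C)C(C)(C)C)[C@H](C)[C@H]2[C@H](C[O-])C1([O-])C#CCO[Si](C)(C)C(C)(C)C | intermediate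
17 | C2 alkynyl carbinol as its bis(trimethylsilyl) ether (primary and tertiary oxygen) | CC1=C[C@H]2C[C@H](C)[C@@H](O[Si](C)(C)C(C)(C)C)[C@H](C)[C@H]2[C@H](CO[Si](C)(C)C)C1(O[Si](C)(C)C)C#CCO[Si](C)(C)C(C)(C)C | intermediate
18 | C1 carbaldehyde with tertiary trimethylsilyl ether at C2 | CC1=C[C@H]2C[C@H](C)[C@@H](O[Si](C)(C)C(C)(C)C)[C@H](C)[C@H]2[C@H](C=O)C1(O[Si](C)(C)C)C#CCO[Si](C)(C)C(C)(C)C | intermediate
19 | 2-(triphenylphosphoranylidene)propanal | CC(C=O)=P(c1ccccc1)(c1ccccc1)c1ccccc1 | starting material
20 | (E)-2-methyl enal at C1 (C6′=C7′ in place) | CC1=C[C@H]2C[C@H](C)[C@@H](O[Si](C)(C)C(C)(C)C)[C@H](C)[C@H]2[C@H](/C=C(C)/C=O)C1(O[Si](C)(C)C)C#CCO[Si](C)(C)C(C)(C)C | intermediate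
21 | ethyltriphenylphosphonium iodide | CC[P+](c1ccccc1)(c1ccccc1)c1ccccc1.[I-] | starting material
22 | (1E,3Z)-iododiene with tertiary trimethylsilyl ether at C2 | CC1=C[C@H]2C[C@H](C)[C@@H](O[Si](C)(C)C(C)(C)C)[C@H](C)[C@H]2[C@H](/C=C(C)/C=C(C)\I)C1(O[Si](C)(C)C)C#CCO[Si](C)(C)C(C)(C)C | intermediate
23 | (1E,3Z)-iododiene tertiary propargylic alcohol | CC1=C[C@H]2C[C@H](C)[C@@H](O[Si](C)(C)C(C)(C)C)[C@H](C)[C@H]2[C@H](/C=C(C)/C=C(C)\I)C1(O)C#CCO[Si](C)(C)C(C)(C)C | intermediate
24 | (E)-exocyclic dienone carrying the (1E,3Z)-iododiene | CC1=C[C@H]2C[C@H](C)[C@@H](O[Si](C)(C)C(C)(C)C)[C@H](C)[C@H]2[C@H](/C=C(C)/C=C(C)\I)/C1=C\C(=O)CO[Si](C)(C)C(C)(C)C | intermediate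
25 | acrylic acid | C=CC(=O)O | starting material
26 | bis(tert-butyldimethylsilyl) ether of 27 | CC1=C[C@H]2C[C@H](C)[C@@H](O[Si](C)(C)C(C)(C)C)[C@H](C)[C@H]2[C@H](/C=C(C)/C=C(C)\C=C\C(=O)O)/C1=C\C(=O)CO[Si](C)(C)C(C)(C)C | intermediate
27 | CNP0219601.2, (2E,4Z,6E)-7-[(1R,2E,4aS,6S,7R,8R,8aR)-7-hydroxy-2-(3-hydroxy-2-oxopropylidene)-3,6,8-trimethyl-1,2,4a,5,6,7,8,8a-octahydronaphthalen-1-yl]-4,6-dimethylhepta-2,4,6-trienoic acid | CC1=C[C@H]2C[C@H](C)[C@@H](O)[C@H](C)[C@H]2[C@H](/C=C(C)/C=C(C)\C=C\C(=O)O)/C1=C\C(=O)CO | target

## Step count and least certain steps

Total step count: 16. Longest linear sequence: 16 steps (1 → 27); all other components are commercial.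

**Step 6 (key step).** The ring closure may go through C1 instead of C4a. Benzyl alkoxide may be lost by β-elimination from the C1 enolate. The cis fusion may erode by re-enolisation toward C4a, because the same base that equilibrates C6 and C8 can also reach C4a. The fallback leaves the anionic manifold. It sets out from 9, which would be treated with t-BuMe2SiOTf (slightly more than one equivalent) and Et3N in CH2Cl2 at −78 → −20 °C. Soft enolisation gives the ring A dienol silyl ether, and the silyl triflate activates the pendant enone for a Mukaiyama–Michael closure with silyl transfer, giving the C7 silyl enol ether F1. Mild acid hydrolysis of F1 followed by brief K2CO3/MeOH equilibration of C6 and C8 would return to the route at 11.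

**Step 7.** Hydride delivery to a carbonyl flanked by two equatorial methyls may show poor facial selectivity (axial and equatorial trajectories are not strongly differentiated), and some 1,2-reduction of the enone may occur. Electron-transfer reductions, which would favour the equatorial carbinol, are excluded because they would reduce the enone first. The fallback replaces substrate control by catalyst control: from 11, an NADPH-dependent ketoreductase selected from a commercial panel (NADP+, i-PrOH, phosphate buffer, 30 °C) would reduce the saturated ketone with enzyme-determined facial selectivity and leave the hindered enone alone, coming back at 12 without any new compound.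

**Step 3.** The benzyl ether oxygen or the ring carbonyl may capture the developing tertiary cation at C8 before the hydride shift (tetrahydrofuran formation with loss of the benzyl group), or elimination to an allylic alcohol may compete. The fallback avoids cationic chemistry. It sets out from 4: Luche reduction (NaBH4, CeCl3, MeOH) masks the enone as the allylic alcohol F2. Hydroboration of the isopropenyl group with 9-BBN and oxidation with NaBO3 gives the diol F3, the trisubstituted ring alkene being much slower. Dess–Martin oxidation of both carbinols regenerates the enone and forms the aldehyde, returning at 6.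

**Step 14.** Oxygen may migrate across the C3=C4 alkene instead of the alkyne, the carbinol may dehydrate toward C1 (enyne formation), or the new exocyclic alkene may not equilibrate fully to E. The fallback changes the mechanism to an acyloxy shift. It sets out from 23, which is converted with KN(SiMe3)2 and Ac2O at −78 °C into the tertiary propargylic acetate F4. The cationic gold complex from AuCl(PPh3) and AgN(SO2CF3)2 in wet 2-butanone promotes a [3,3] acyloxy migration to the allenyl acetate F5, whose hydrolysis in the same flask gives the enone and returns at 24. The regiochemistry is then fixed by the six-membered acyloxy transfer.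

**Step 15.** The Z geometry at C4′=C5′ may erode through reversible hydridopalladium addition, and insertion at the hindered α-methyl alkenylpalladium may be slow. The fallback replaces carbopalladation by transmetalation. It sets out from 24, which is coupled under Stille conditions (Pd2(dba)3, AsPh3, N-methylpyrrolidone, 23 °C) with (E)-3-(tributylstannyl)acrylic acid F6, obtained by saponification of its ethyl ester. Both alkene geometries are carried over from the partners, and the route is rejoined at 26.

## Further compounds

F1 | step 6 | cis-fused 1-[(benzyloxy)methyl]-7-[(tert-butyldimethylsilyl)oxy]-3,6,8-trimethyl-4a,5,8,8a-tetrahydronaphthalen-2(1H)-one (C6=C7 silyl enol ether) | CC1=C[C@H]2CC(C)=C(O[Si](C)(C)C(C)(C)C)C(C)[C@H]2[C@H](COCc3ccccc3)C1=O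
F0 | step 7 | none | none
F2 | step 3 | 6-[(benzyloxy)methyl]-2-methyl-5-(prop-1-en-2-yl)cyclohex-2-en-1-ol (ring centers as in 4; carbinol epimers) | CC1=CC[C@@H](C(C)=C)[C@H](COCc2ccccc2)C1O
F3 | step 3 | 6-[(benzyloxy)methyl]-5-(1-hydroxypropan-2-yl)-2-methylcyclohex-2-en-1-ol (ring centers as in 4; C8 and carbinol epimers) | CC1=CC[C@@H](C(C)CO)[C@H](COCc2ccccc2)C1O
F4 | step 14 | tertiary propargylic acetate of 23 | CC1=C[C@H]2C[C@H](C)[C@@H](O[Si](C)(C)C(C)(C)C)[C@H](C)[C@H]2[C@H](/C=C(C)/C=C(C)\I)C1(OC(C)=O)C#CCO[Si](C)(C)C(C)(C)C
F5 | step 14 | allenyl acetate formed from F4 by [3,3] acyloxy shift | CC1=C[C@H]2C[C@H](C)[C@@H](O[Si](C)(C)C(C)(C)C)[C@H](C)[C@H]2[C@H](/C=C(C)/C=C(C)\I)C1=C=C(OC(C)=O)CO[Si](C)(C)C(C)(C)C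
F6 | step 15 | (E)-3-(tributylstannyl)acrylic acid | CCCC[Sn](CCCC)(CCCC)/C=C/C(=O)O
A1 | alternative 1 | cis-fused 7-[(tert-butyldimethylsilyl)oxy]-3,6,8-trimethyl-4a,5,6,7,8,8a-hexahydronaphthalen-2(1H)-one | CC1=C[C@H]2C[C@H](C)[C@@H](O[Si](C)(C)C(C)(C)C)[C@H](C)[C@H]2CC1=O
A2 | alternative 1 | (7E)-5-[(tert-butyldimethylsilyl)oxy]-4,6-dimethyl-9-oxoundec-7-enal | O=CCC[C@H](C)[C@@H](O[Si](C)(C)C(C)(C)C)[C@H](C)/C=C/C(=O)CC
A3 | alternative 2 | cis-fused ethyl 2-[(tert-butyldimethylsilyl)oxy]-3,6,8-trimethyl-7-[(triethylsilyl)oxy]-1,2,4a,7,8,8a-hexahydronaphthalene-1-carboxylate | CC1=C[C@H]2C=C(C)[C@@H](O[Si](CC)(CC)CC)[C@H](C)[C@H]2[C@H](C(=O)OCC)[C@@H]1O[Si](C)(C)C(C)(C)C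
A4 | alternative 2 | ethyl (4Z)-3-[(tert-butyldimethylsilyl)oxy]-2-{4,6-dimethyl-5-[(triethylsilyl)oxy]cyclohex-2-en-1-yl}-5-iodo-4-methylpent-4-enoate | I/C=C(/C)[C@@H](O[Si](C)(C)C(C)(C)C)[C@@H](C(=O)OCC)[C@H]1C=C[C@H](C)[C@@H](O[Si](CC)(CC)CC)[C@@H]1C
A5 | alternative 3 | methyl 2-[(2-ethyl-1,3-dioxolan-2-yl)methyl]-3,5-dimethyl-4-oxocyclohexanecarboxylate | COC(=O)[C@H]1C[C@H](C)C(=O)[C@H](C)[C@H]1CC2(CC)OCCO2
A6 | alternative 3 | 3-pentanone | CCC(=O)CC
A7 | alternative 3 | methyl 2-{1-[(tert-butoxycarbonyl)oxy]-2-(2-ethyl-1,3-dioxolan-2-yl)ethyl}acrylate (racemic) | COC(=O)C(=C)C(CC1(CC)OCCO1)OC(=O)OC(C)(C)C
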